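**Retrosynthetic overview**

1. Target 22 is epicatechin-(4β→8)-epicatechin-(4β→8)-catechin-(4β→8)-epicatechin (units 1–4 from the top). The last bond made is C4(unit 2)–C8(unit 3), a 2+2 union of the 8-bromo-capped, C4-thioether upper dimer 20 with the lower dimer 18, followed by global hydrogenolysis.
2. Unit 3 (2,3-trans-3,4-cis) is the C3 epimer of a 4β-linked epicatechin unit. It is therefore made from the epicatechin–epicatechin dimer 16 by oxidation at C3 and hydride return from the α face, so all four units come from one monomer, 12.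
3. Monomer 12 comes from racemic flavan-3-one 11 (dynamic kinetic transfer hydrogenation sets C2 and C3), and 11 from 4H-chromene 10. Ring C of 10 is closed in one operation by a [3+3] annulation of α-silyloxy ketone 8 with 2-bromobenzyl chloride 5: C3–C4 by enolate C-benzylation and O1–C8a by enolate O-arylation.
4. Enabling feature: O1 and C3 flank C2, so at the C2-ketone level O1–C2–C3 is an ambident enolate (O and C nucleophile) whose only enolisable carbon is C3, because C3 carries the oxygen. C8a and C4 flank C4a on the phloroglucinol ring A, so a 2-halobenzyl halide is the matching 1,3-dielectrophile.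
5. Ring order: rings A and B are bought as benzene derivatives; ring C of the monomer is the only ring formed (step 6); the interflavan bonds follow (steps 12, 16, 17).

Key step: step 6

Assumption: unit 3 is read from the SMILES as (2R,3S) with its C4 aryl group cis to the 3-OH (4β). The ruthenium catalyst in step 8 is used as the antipode that gives the (2R,3R) alcohol; it is fixed on the first run by comparison with the benzyl ether of natural (−)-epicatechin.

**Route**

Step 1
Reactants: 1 5-bromobenzene-1,3-diol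
Product: 2 1,3-bis(benzyloxy)-5-bromobenzene
Conditions: BnBr, K2CO3, DMF, 60 °C
Reagents that add atoms: benzyl bromide (BrCc1ccccc1)
Why: Williamson ether synthesis of both phenols; no stereocentre is involved.

Step 2
Reactants: 2 1,3-bis(benzyloxy)-5-bromobenzene
Product: 3 2-bromo-4,6-bis(benzyloxy)benzaldehyde
Conditions: POCl3, DMF, 70 °C; then ice-water
Reagents that add atoms: N,N-dimethylformamide (CN(C)C=O); water (O)
Why: Vilsmeier–Haack formylation should go para to one benzyloxy group and ortho to bromine rather than at the hindered carbon between the two ethers, as with the dimethyl ether analogue; the minor 4-bromo-2,6-isomer is removed by crystallisation.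

Step 3
Reactants: 3 2-bromo-4,6-bis(benzyloxy)benzaldehyde
Product: 4 [2-bromo-4,6-bis(benzyloxy)phenyl]methanol
Conditions: NaBH4, MeOH/THF, 0 °C
Reagents that add atoms: none
Why: Borohydride reduction of an aryl aldehyde; the aryl bromide and benzyl ethers are inert.

Step 4
Reactants: 4 [2-bromo-4,6-bis(benzyloxy)phenyl]methanol
Product: 5 1,5-bis(benzyloxy)-3-bromo-2-(chloromethyl)benzene
Conditions: SOCl2, pyridine, CH2Cl2, 0 °C; used crude at once
Reagents that add atoms: thionyl chloride (ClS(Cl)=O)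
Why: Chlorodehydroxylation of an electron-rich benzylic alcohol through its chlorosulfite; the labile 2,4-dialkoxybenzyl chloride is not stored.

Step 5
Reactants: 6 1-[3,4-bis(benzyloxy)phenyl]ethanone
Product: 8 1-[3,4-bis(benzyloxy)phenyl]-2-[tri(propan-2-yl)silyloxy]ethanone, via silyl enol ether 7 (not isolated)
Conditions: i-Pr3SiOTf, Et3N, CH2Cl2, 0 °C; aqueous wash; then mCPBA, CH2Cl2, −20 → 0 °C
Reagents that add atoms: tri(propan-2-yl)silyl trifluoromethanesulfonate (CC(C)[Si](C(C)C)(C(C)C)OS(=O)(=O)C(F)(F)F); mCPBA (OOC(=O)c1cccc(Cl)c1)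
Why: Rubottom oxidation: epoxidation of the silyl enol ether and 1,4-silyl shift should give the α-silyloxy ketone directly.

Step 6
Reactants: 8 1-[3,4-bis(benzyloxy)phenyl]-2-[tri(propan-2-yl)silyloxy]ethanone; 5 1,5-bis(benzyloxy)-3-bromo-2-(chloromethyl)benzene
Product: 10 5,7-bis(benzyloxy)-2-[3,4-bis(benzyloxy)phenyl]-3-[tri(propan-2-yl)silyloxy]-4H-chromene, via C-benzylated ketone 9 (not isolated)
Conditions: LiN(SiMe3)2, THF, −78 °C; then 5, Bu4NI (cat.), −78 → 23 °C; then CuI (10 mol %), 1,10-phenanthroline, Cs2CO3, DMF, 100 °C (one pot)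
Reagents that add atoms: none
Why: Proposed new method: the lithium enolate of 8 is C-benzylated at C3 by the ionisation-prone 2,4-dialkoxybenzyl chloride 5 (C3–C4); after the switch to Cs2CO3/DMF the re-formed enolate of 9, in the geometry that puts O1 cis to the benzyl arm, should undergo CuI-catalysed intramolecular Ullmann-type O-arylation at the C8a bromide (O1–C8a). The closest known reaction types are the copper-catalysed domino C-benzylation/O-arylation of 2-bromobenzyl bromides with 1,3-dicarbonyl compounds to 4H-chromenes and the copper- or palladium-catalysed intramolecular O-arylation of ketone enolates to benzofurans; the extension is to a mono-ketone whose enolate is first made stoichiometrically. Ring C closes as a six-membered ring by C(aryl)–O bond formation; the alternative C-arylation at C3 would give a four-membered ring and is excluded. No stereocentre is set, since C3 of 9 becomes sp2 in 10, and C2 and C3 are left for step 8. The selectivities needed are C- over O-benzylation (lithium enolate in THF), mono- over dialkylation (C3 of 9 is tertiary and hindered) and O1- over O3-arylation; the last is secured because O3 carries the bulky, slow-migrating i-Pr3Si group and lies trans to O1 in the reacting enolate.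

Step 7
Reactants: 10 5,7-bis(benzyloxy)-2-[3,4-bis(benzyloxy)phenyl]-3-[tri(propan-2-yl)silyloxy]-4H-chromene
Product: 11 rac-5,7-bis(benzyloxy)-2-[3,4-bis(benzyloxy)phenyl]chroman-3-one (tetra-O-benzylflavan-3-one)
Conditions: Bu4NF, AcOH, THF, 0 °C, under argon
Reagents that add atoms: none
Why: Fluoride desilylation of the silyl enol ether releases the C3 enolate, which acetic acid protonates at C2 to give the racemic ketone; acid hydrolysis is avoided because it would open ring C at C2.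

Step 8
Reactants: 11 rac-tetra-O-benzylflavan-3-one
Product: 12 (2R,3R)-5,7-bis(benzyloxy)-2-[3,4-bis(benzyloxy)phenyl]chroman-3-ol (5,7,3',4'-tetra-O-benzyl-(−)-epicatechin)
Conditions: RuCl(TsDPEN)(p-cymene) (2 mol %, antipode chosen for the (2R,3R) alcohol), HCO2H/Et3N (5:2), CH2Cl2, 35 °C
Reagents that add atoms: none
Why: Noyori asymmetric transfer hydrogenation with dynamic kinetic resolution, as for other α-aryl cyclic ketones: C2 (benzylic, α to the ketone and to O1) racemises through the enol under Et3N, the catalyst should reduce the (2R)-ketone faster, and hydride enters C3 anti to the C2 aryl group to give the 2,3-cis (2R,3R) alcohol.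

Step 9
Reactants: 12 tetra-O-benzyl-(−)-epicatechin
Product: 13 (2R,3R)-3,5,7-tris(benzyloxy)-2-[3,4-bis(benzyloxy)phenyl]chromane (penta-O-benzyl-(−)-epicatechin)
Conditions: NaH, BnBr, Bu4NI (cat.), DMF, 0 → 23 °C
Reagents that add atoms: benzyl bromide (BrCc1ccccc1)
Why: Williamson etherification of the 3-OH, which marks the bottom unit so that only one hydroxyl is free in dimer 16; C2 and C3 are untouched.

Step 10
Reactants: 12 tetra-O-benzyl-(−)-epicatechin
Product: 14 (2R,3R,4S)-5,7-bis(benzyloxy)-2-[3,4-bis(benzyloxy)phenyl]-4-(2-ethoxyethoxy)chroman-3-ol (4β-(2-ethoxyethoxy) derivative)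
Conditions: DDQ, 2-ethoxyethanol, CH2Cl2, 23 °C
Reagents that add atoms: 2-ethoxyethanol (CCOCCO)
Why: DDQ benzylic oxidation: hydride abstraction at C4 gives the cation stabilised by the 5- and 7-oxygens of ring A, and the alcohol adds trans to the 3-OH and the C2 aryl group (4β).

Step 11
Reactants: 14 4β-(2-ethoxyethoxy)-tetra-O-benzyl-epicatechin
Product: 15 8-bromo-4β-(2-ethoxyethoxy)-5,7,3',4'-tetra-O-benzyl-epicatechin
Conditions: N-bromosuccinimide, CH2Cl2, −78 → 0 °C
Reagents that add atoms: N-bromosuccinimide (O=C1CCC(=O)N1Br)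
Why: Electrophilic aromatic bromination of ring A should go to C8, which is more accessible than C6 between two benzyloxy groups; the bromine caps the nucleophilic position of the future top unit.

Step 12
Reactants: 14 4β-(2-ethoxyethoxy)-tetra-O-benzyl-epicatechin; 13 penta-O-benzyl-(−)-epicatechin (3 equiv, excess recovered)
Product: 16 5,7,3',4'-tetra-O-benzyl-epicatechin-(4β→8)-3,5,7,3',4'-penta-O-benzyl-epicatechin
Conditions: Me3SiOTf (cat.), CH2Cl2, −78 °C; Et3N quench
Reagents that add atoms: none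
Why: Lewis acid ionisation of the C4 ether and Friedel–Crafts attack by C8 of 13, trans to the axial 3-OH and the C2 aryl group, should give the 4β bond; excess 13 suppresses self-condensation of 14.

Step 13
Reactants: 16 epicatechin-(4β→8)-epicatechin dimer
Product: 17 the upper-unit C3 ketone of 16 (upper unit 2R, 3-oxo, 4β-aryl)
Conditions: Dess–Martin periodinane, CH2Cl2, 0 → 23 °C
Reagents that add atoms: none
Why: Dess–Martin oxidation of the only free hydroxyl under neutral conditions, as in the oxidation of benzylated catechin to the flavan-3-one.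

Step 14
Reactants: 17 dimer ketone
Product: 18 5,7,3',4'-tetra-O-benzyl-catechin-(4β→8)-3,5,7,3',4'-penta-O-benzyl-epicatechin (upper unit 2R,3S, 3-OH cis to the 4β-aryl group)
Conditions: NaBH4, CeCl3·7H2O, MeOH/THF, −78 °C
Reagents that add atoms: none
Why: Luche reduction: the pseudo-axial 4β-aryl group shields the β face of the C3 carbonyl, so hydride should enter from the α face and place the 3-OH β (equatorial, 2,3-trans-3,4-cis); the cold, weakly basic medium limits enolisation at C2 and C4.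

Step 15
Reactants: 14 4β-(2-ethoxyethoxy)-tetra-O-benzyl-epicatechin
Product: 19 4β-[(2,6-dimethylphenyl)sulfanyl]-5,7,3',4'-tetra-O-benzyl-epicatechin
Conditions: 2,6-dimethylbenzenethiol (3 equiv), BF3·OEt2, CH2Cl2, −78 → −20 °C
Reagents that add atoms: 2,6-dimethylbenzenethiol (Cc1cccc(C)c1S)
Why: Lewis acid-mediated capture of the C4 cation by the thiol from the β face, as in thiolysis of procyanidins; the excess thiol outruns self-condensation.

Step 16
Reactants: 15 8-bromo-4β-(2-ethoxyethoxy) electrophile; 19 4β-thioether nucleophile (1.2 equiv)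
Product: 20 8-bromo-5,7,3',4'-tetra-O-benzyl-epicatechin-(4β→8)-4β-[(2,6-dimethylphenyl)sulfanyl]-5,7,3',4'-tetra-O-benzyl-epicatechin
Conditions: BF3·OEt2, CH2Cl2, −78 → −40 °C
Reagents that add atoms: none
Why: Orthogonal activation: the hard Lewis acid ionises only the C4–O ether of 15, C8 of 19 attacks from the β face (4β), the hindered aryl thioether survives, and the 8-bromo cap prevents self-condensation.

Step 17
Reactants: 20 upper dimer; 18 lower dimer (1.2 equiv)
Product: 21 protected tetramer: 8-bromo-epicatechin-(4β→8)-epicatechin-(4β→8)-catechin-(4β→8)-epicatechin with all sixteen phenols and the 3-OH of unit 4 benzylated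
Conditions: AgOTf, 2,6-di-tert-butylpyridine, 4 Å MS, CH2Cl2, −40 → 0 °C
Reagents that add atoms: none
Why: Thiophilic activation of a 4-thioflavan by a silver salt gives the C4 cation of unit 2, and Friedel–Crafts attack by C8 of the top unit of 18, trans to the 3-OH and C2 aryl group of unit 2, should set the 4β bond; neither partner can self-condense.

Step 18
Reactants: 21 protected tetramer
Product: 22 epicatechin-(4β→8)-epicatechin-(4β→8)-catechin-(4β→8)-epicatechin (CNP0236700.5)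
Conditions: H2 (1 atm), Pd(OH)2/C, Et3N, THF/MeOH/H2O, 23 °C; filtration and lyophilisation
Reagents that add atoms: none
Why: Global hydrogenolysis of seventeen benzyl ethers and the aryl bromide; Et3N takes up HBr so that the acid-labile interflavan bonds survive.

**Compound list**

1 | 5-bromobenzene-1,3-diol | Oc1cc(O)cc(Br)c1 | starting material
2 | 1,3-bis(benzyloxy)-5-bromobenzene | Brc1cc(OCc2ccccc2)cc(OCc2ccccc2)c1 | intermediate
3 | 2-bromo-4,6-bis(benzyloxy)benzaldehyde | O=Cc1c(Br)cc(OCc2ccccc2)cc1OCc1ccccc1 | intermediate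
4 | [2-bromo-4,6-bis(benzyloxy)phenyl]methanol | OCc1c(Br)cc(OCc2ccccc2)cc1OCc1ccccc1 | intermediate
5 | 1,5-bis(benzyloxy)-3-bromo-2-(chloromethyl)benzene | ClCc1c(Br)cc(OCc2ccccc2)cc1OCc1ccccc1 | intermediate
6 | 1-[3,4-bis(benzyloxy)phenyl]ethanone | CC(=O)c1ccc(OCc2ccccc2)c(OCc2ccccc2)c1 | starting material
7 | {1-[3,4-bis(benzyloxy)phenyl]ethenyloxy}tri(propan-2-yl)silane | C=C(O[Si](C(C)C)(C(C)C)C(C)C)c1ccc(OCc2ccccc2)c(OCc2ccccc2)c1 | intermediate
8 | 1-[3,4-bis(benzyloxy)phenyl]-2-[tri(propan-2-yl)silyloxy]ethanone | O=C(CO[Si](C(C)C)(C(C)C)C(C)C)c1ccc(OCc2ccccc2)c(OCc2ccccc2)c1 | intermediate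
9 | rac-1-[3,4-bis(benzyloxy)phenyl]-3-[2-bromo-4,6-bis(benzyloxy)phenyl]-2-[tri(propan-2-yl)silyloxy]propan-1-one | O=C(c1ccc(OCc2ccccc2)c(OCc2ccccc2)c1)C(O[Si](C(C)C)(C(C)C)C(C)C)Cc1c(Br)cc(OCc2ccccc2)cc1OCc1ccccc1 | intermediate
10 | 5,7-bis(benzyloxy)-2-[3,4-bis(benzyloxy)phenyl]-3-[tri(propan-2-yl)silyloxy]-4H-chromene | CC(C)[Si](OC1=C(c2ccc(OCc3ccccc3)c(OCc3ccccc3)c2)Oc2cc(OCc3ccccc3)cc(OCc3ccccc3)c2C1)(C(C)C)C(C)C | intermediate
11 | rac-5,7-bis(benzyloxy)-2-[3,4-bis(benzyloxy)phenyl]chroman-3-one | O=C1Cc2c(OCc3ccccc3)cc(OCc3ccccc3)cc2OC1c1ccc(OCc3ccccc3)c(OCc3ccccc3)c1 | intermediate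
12 | (2R,3R)-5,7-bis(benzyloxy)-2-[3,4-bis(benzyloxy)phenyl]chroman-3-ol | c1c(OCc3ccccc3)cc(OCc3ccccc3)c2c1O[C@H](c1ccc(OCc3ccccc3)c(OCc3ccccc3)c1)[C@H](O)C2 | intermediate
13 | (2R,3R)-3,5,7-tris(benzyloxy)-2-[3,4-bis(benzyloxy)phenyl]chromane | c1c(OCc3ccccc3)cc(OCc3ccccc3)c2c1O[C@H](c1ccc(OCc3ccccc3)c(OCc3ccccc3)c1)[C@H](OCc3ccccc3)C2 | intermediate
14 | (2R,3R,4S)-5,7-bis(benzyloxy)-2-[3,4-bis(benzyloxy)phenyl]-4-(2-ethoxyethoxy)chroman-3-ol | c1c(OCc3ccccc3)cc(OCc3ccccc3)c2c1O[C@H](c1ccc(OCc3ccccc3)c(OCc3ccccc3)c1)[C@H](O)[C@H]2OCCOCC | intermediate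
15 | 8-bromo-4β-(2-ethoxyethoxy)-5,7,3',4'-tetra-O-benzyl-epicatechin | Brc1c(OCc3ccccc3)cc(OCc3ccccc3)c2c1O[C@H](c1ccc(OCc3ccccc3)c(OCc3ccccc3)c1)[C@H](O)[C@H]2OCCOCC | intermediate
16 | 5,7,3',4'-tetra-O-benzyl-epicatechin-(4β→8)-3,5,7,3',4'-penta-O-benzyl-epicatechin | c1c(OCc3ccccc3)cc(OCc3ccccc3)c2c1O[C@H](c1ccc(OCc3ccccc3)c(OCc3ccccc3)c1)[C@H](O)[C@H]2c1c(OCc3ccccc3)cc(OCc3ccccc3)c2c1O[C@H](c1ccc(OCc3ccccc3)c(OCc3ccccc3)c1)[C@H](OCc3ccccc3)C2 | intermediate
17 | upper-unit C3 ketone of 16 | c1c(OCc3ccccc3)cc(OCc3ccccc3)c2c1O[C@H](c1ccc(OCc3ccccc3)c(OCc3ccccc3)c1)C(=O)[C@H]2c1c(OCc3ccccc3)cc(OCc3ccccc3)c2c1O[C@H](c1ccc(OCc3ccccc3)c(OCc3ccccc3)c1)[C@H](OCc3ccccc3)C2 | intermediate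
18 | 5,7,3',4'-tetra-O-benzyl-catechin-(4β→8)-3,5,7,3',4'-penta-O-benzyl-epicatechin | c1c(OCc3ccccc3)cc(OCc3ccccc3)c2c1O[C@H](c1ccc(OCc3ccccc3)c(OCc3ccccc3)c1)[C@@H](O)[C@H]2c1c(OCc3ccccc3)cc(OCc3ccccc3)c2c1O[C@H](c1ccc(OCc3ccccc3)c(OCc3ccccc3)c1)[C@H](OCc3ccccc3)C2 | intermediate
19 | 4β-[(2,6-dimethylphenyl)sulfanyl]-5,7,3',4'-tetra-O-benzyl-epicatechin | c1c(OCc3ccccc3)cc(OCc3ccccc3)c2c1O[C@H](c1ccc(OCc3ccccc3)c(OCc3ccccc3)c1)[C@H](O)[C@H]2Sc1c(C)cccc1C | intermediate
20 | 8-bromo-tetra-O-benzyl-epicatechin-(4β→8)-4β-[(2,6-dimethylphenyl)sulfanyl]-tetra-O-benzyl-epicatechin | Brc1c(OCc3ccccc3)cc(OCc3ccccc3)c2c1O[C@H](c1ccc(OCc3ccccc3)c(OCc3ccccc3)c1)[C@H](O)[C@H]2c1c(OCc3ccccc3)cc(OCc3ccccc3)c2c1O[C@H](c1ccc(OCc3ccccc3)c(OCc3ccccc3)c1)[C@H](O)[C@H]2Sc1c(C)cccc1C | intermediate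
21 | protected tetramer (8-bromo on unit 1, seventeen benzyl ethers) | Brc1c(OCc3ccccc3)cc(OCc3ccccc3)c2c1O[C@H](c1ccc(OCc3ccccc3)c(OCc3ccccc3)c1)[C@H](O)[C@H]2c1c(OCc3ccccc3)cc(OCc3ccccc3)c2c1O[C@H](c1ccc(OCc3ccccc3)c(OCc3ccccc3)c1)[C@H](O)[C@H]2c1c(OCc3ccccc3)cc(OCc3ccccc3)c2c1O[C@H](c1ccc(OCc3ccccc3)c(OCc3ccccc3)c1)[C@@H](O)[C@H]2c1c(OCc3ccccc3)cc(OCc3ccccc3)c2c1O[C@H](c1ccc(OCc3ccccc3)c(OCc3ccccc3)c1)[C@H](OCc3ccccc3)C2 | intermediate
22 | epicatechin-(4β→8)-epicatechin-(4β→8)-catechin-(4β→8)-epicatechin | Oc1cc(O)c2c(c1)O[C@H](c1ccc(O)c(O)c1)[C@H](O)[C@H]2c1c(O)cc(O)c2c1O[C@H](c1ccc(O)c(O)c1)[C@H](O)[C@H]2c1c(O)cc(O)c2c1O[C@H](c1ccc(O)c(O)c1)[C@@H](O)[C@H]2c1c(O)cc(O)c2c1O[C@H](c1ccc(O)c(O)c1)[C@H](O)C2 | target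

**Step count and risks**

Total step count: 18. Longest linear sequence: 13 steps (1, 2, 3, 4, 6, 7, 8, 10, 12, 13, 14, 17, 18).

Steps most likely to fail:

Step 6. The enolate O-arylation of the electron-rich aryl bromide may be slow. The silyl group may move between the two enediolate oxygens, which would open a five-membered ring closure through O3. O-benzylation may compete in the first stage. The fallback sets out from 8 and 5 and comes back at 11. It separates the two bond formations and makes the aryl ether from an alcohol instead of an enolate. 8 is alkylated with 5 (LiN(SiMe3)2, THF) and ketone 9 is isolated. NaBH4 reduces the C2 ketone to 1-[3,4-bis(benzyloxy)phenyl]-3-[2-bromo-4,6-bis(benzyloxy)phenyl]-2-[tri(propan-2-yl)silyloxy]propan-1-ol F1, a diastereomer mixture in which only O1 is free. A palladium-catalysed intramolecular aryl ether formation (Pd(OAc)2, 2-(di-tert-butylphosphino)-1,1'-binaphthyl, Cs2CO3, toluene, 80 °C), a known chroman synthesis, closes ring C to 5,7-bis(benzyloxy)-2-[3,4-bis(benzyloxy)phenyl]-3-[tri(propan-2-yl)silyloxy]chromane F2. Bu4NF gives the racemic cis/trans flavan-3-ol mixture F3, and Dess–Martin oxidation returns the route at 11.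

Step 8. Enantioface discrimination may be poor, or racemisation at C2 too slow, for a ketone flanked by two sp3 carbons. The fallback sets out from 11 and comes back at 12. It uses substrate control followed by classical resolution. LiBH(s-Bu)3 in THF at −78 °C should give the racemic 2,3-cis alcohol, that is 12 together with its enantiomer (2S,3S)-5,7-bis(benzyloxy)-2-[3,4-bis(benzyloxy)phenyl]chroman-3-ol F4. Acylation with (1S)-camphanic chloride (Et3N, DMAP) gives the diastereomeric camphanates, the (2R,3R) ester F5 and the (2S,3S) ester F6, which are separated by crystallisation or chromatography. K2CO3/MeOH methanolysis of F5 returns 12.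

Step 14. The α-aryl ketone 17 may epimerise at C4 or C2 before reduction, or hydride may enter partly from the β face. The fallback sets out from 13 and comes back at 18. It takes the 2,3-trans unit from the chiral pool instead of inverting C3. Commercial (+)-catechin is benzylated (BnBr, K2CO3, DMF) to 5,7,3',4'-tetra-O-benzyl-(+)-catechin F7. DDQ and 2-ethoxyethanol give its 4-(2-ethoxyethoxy) derivative F8, which is coupled with 13 (Me3SiOTf, CH2Cl2, −78 °C). The catechin-type C4 cation gives both C4 epimers: the 3,4-trans (4α) dimer F9, expected to predominate, and the 3,4-cis (4β) dimer 18, which is separated by chromatography.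

Further compounds
F1 | step 6 | 1-[3,4-bis(benzyloxy)phenyl]-3-[2-bromo-4,6-bis(benzyloxy)phenyl]-2-[tri(propan-2-yl)silyloxy]propan-1-ol (diastereomer mixture) | OC(c1ccc(OCc2ccccc2)c(OCc2ccccc2)c1)C(O[Si](C(C)C)(C(C)C)C(C)C)Cc1c(Br)cc(OCc2ccccc2)cc1OCc1ccccc1
F2 | step 6 | 5,7-bis(benzyloxy)-2-[3,4-bis(benzyloxy)phenyl]-3-[tri(propan-2-yl)silyloxy]chromane (racemic cis/trans mixture) | CC(C)[Si](OC1Cc2c(OCc3ccccc3)cc(OCc3ccccc3)cc2OC1c1ccc(OCc3ccccc3)c(OCc3ccccc3)c1)(C(C)C)C(C)C
F3 | step 6 | 5,7-bis(benzyloxy)-2-[3,4-bis(benzyloxy)phenyl]chroman-3-ol (racemic cis/trans mixture) | OC1Cc2c(OCc3ccccc3)cc(OCc3ccccc3)cc2OC1c1ccc(OCc3ccccc3)c(OCc3ccccc3)c1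
F4 | step 8 | (2S,3S)-5,7-bis(benzyloxy)-2-[3,4-bis(benzyloxy)phenyl]chroman-3-ol | c1c(OCc3ccccc3)cc(OCc3ccccc3)c2c1O[C@@H](c1ccc(OCc3ccccc3)c(OCc3ccccc3)c1)[C@@H](O)C2
F5 | step 8 | (1S,4R)-camphanate of 12 | c1c(OCc3ccccc3)cc(OCc3ccccc3)c2c1O[C@H](c1ccc(OCc3ccccc3)c(OCc3ccccc3)c1)[C@H](OC(=O)[C@@]45CC[C@@](C)(C(=O)O4)C5(C)C)C2
F6 | step 8 | (1S,4R)-camphanate of F4 | c1c(OCc3ccccc3)cc(OCc3ccccc3)c2c1O[C@@H](c1ccc(OCc3ccccc3)c(OCc3ccccc3)c1)[C@@H](OC(=O)[C@@]45CC[C@@](C)(C(=O)O4)C5(C)C)C2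
F7 | step 14 | (2R,3S)-5,7-bis(benzyloxy)-2-[3,4-bis(benzyloxy)phenyl]chroman-3-ol (tetra-O-benzyl-(+)-catechin) | c1c(OCc3ccccc3)cc(OCc3ccccc3)c2c1O[C@H](c1ccc(OCc3ccccc3)c(OCc3ccccc3)c1)[C@@H](O)C2
F8 | step 14 | 4β-(2-ethoxyethoxy)-5,7,3',4'-tetra-O-benzyl-catechin | c1c(OCc3ccccc3)cc(OCc3ccccc3)c2c1O[C@H](c1ccc(OCc3ccccc3)c(OCc3ccccc3)c1)[C@@H](O)[C@H]2OCCOCC
F9 | step 14 | 5,7,3',4'-tetra-O-benzyl-catechin-(4α→8)-3,5,7,3',4'-penta-O-benzyl-epicatechin | c1c(OCc3ccccc3)cc(OCc3ccccc3)c2c1O[C@H](c1ccc(OCc3ccccc3)c(OCc3ccccc3)c1)[C@@H](O)[C@@H]2c1c(OCc3ccccc3)cc(OCc3ccccc3)c2c1O[C@H](c1ccc(OCc3ccccc3)c(OCc3ccccc3)c1)[C@H](OCc3ccccc3)C2
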